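**Retrosynthetic overview**

1. Target 19 is the debenzylated form of 18, and the C4 methyl of 18 comes from the C4 ester of tetrahydrofuran 15 (reduce, mesylate, hydride).
2. Key disconnection C4–C5 of 15: C5 is a benzylic CH bound to O1 that carries ring B and lies five atoms from C4 (C4–C3–C2–O1–C5), so diazo ester 14, the 3,4,5-trimethoxybenzyl ether of the C2 carbinol, already holds every ring atom and a rhodium carbenoid at C4 can insert into the O–CH2 C–H.
3. 14 comes from ester 12 by deacylative diazo transfer; 12 from alkene 8 (hydroboration, oxidation, esterification); the O1–C5 bond of 8 from Williamson etherification of alcohol 6 with chloride 7.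
4. The syn C2/C3 pair of 6 comes from asymmetric (Z)-crotylboration of aldehyde 2 (benzylated 1) with cis-2-butene 3.
5. Ring order: rings A and B are bought intact; the tetrahydrofuran is the only ring made, in step 8.

Key step: step 8

Remark: the ring is numbered O1, C2 (carries ring A, 3-hydroxy-4,5-dimethoxyphenyl), C3, C4, C5 (carries ring B, 3,4,5-trimethoxyphenyl). The target SMILES is read as (2R,3S,4S,5S): ring A cis to the C3 methyl, the two methyls trans, ring B trans to the C4 methyl and cis to ring A. Compounds 1, 3, 7 and all reagents named are taken as commercial.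

**Route**

Step 1
Reactants: 1 3-hydroxy-4,5-dimethoxybenzaldehyde
Product: 2 3-(benzyloxy)-4,5-dimethoxybenzaldehyde
Conditions: BnBr, K2CO3, DMF, rt
Reagents that add atoms: benzyl bromide, BrCc1ccccc1
Why: Williamson O-alkylation (SN2) of the potassium phenoxide masks the acidic phenol as a benzyl ether that withstands the bases, hydrides and the carbenoid step and is removable at the end by hydrogenolysis.

Step 2
Reactants: 2 3-(benzyloxy)-4,5-dimethoxybenzaldehyde, 3 cis-2-butene
Product: 6 (1R,2S)-1-[3-(benzyloxy)-4,5-dimethoxyphenyl]-2-methylbut-3-en-1-ol, via B-(Z)-crotyldiisopinocampheylborane 4 (not isolated), via diisopinocampheylborinate 5 (not isolated)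
Conditions: 3, n-BuLi, KOt-Bu, THF, −78 to −45 °C; (+)-Ipc2BOMe, −78 °C; BF3·OEt2; 2, −78 °C; then NaOH, H2O2, 0 °C to rt
Reagents that add atoms: (+)-B-methoxydiisopinocampheylborane [(+)-Ipc2BOMe, the enantiomer derived from (−)-α-pinene], COB([C@H]1C[C@H]2C[C@@H]([C@@H]1C)C2(C)C)[C@H]1C[C@H]2C[C@@H]([C@@H]1C)C2(C)C (its boron and isopinocampheyl groups appear in 4 and 5 only)
Why: Asymmetric crotylboration (Brown type) through a closed chair Zimmerman–Traxler transition state, in which the Z geometry of crotylborane 4, kept by metalating cis-2-butene at or below −45 °C, becomes the syn C2/C3 relationship and the isopinocampheyl groups of the (+)-series direct addition to the Re face of aldehyde 2, setting the future C2 as R and C3 as S by reagent control.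

Step 3
Reactants: 6 (1R,2S)-1-[3-(benzyloxy)-4,5-dimethoxyphenyl]-2-methylbut-3-en-1-ol, 7 3,4,5-trimethoxybenzyl chloride
Product: 8 1-(benzyloxy)-2,3-dimethoxy-5-[(1R,2S)-2-methyl-1-[(3,4,5-trimethoxyphenyl)methoxy]but-3-en-1-yl]benzene
Conditions: NaH, DMF, 0 °C to rt
Reagents that add atoms: none
Why: Williamson ether synthesis in which the sodium alkoxide of 6 displaces chloride from the primary benzylic carbon of 7 (SN2), forming the O1–C5 bond without touching C2 or C3 in a substrate that carries no base-labile group.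

Step 4
Reactants: 8 1-(benzyloxy)-2,3-dimethoxy-5-[(1R,2S)-2-methyl-1-[(3,4,5-trimethoxyphenyl)methoxy]but-3-en-1-yl]benzene
Product: 10 (3S,4R)-4-[3-(benzyloxy)-4,5-dimethoxyphenyl]-3-methyl-4-[(3,4,5-trimethoxyphenyl)methoxy]butan-1-ol, via B-alkyl-9-borabicyclo[3.3.1]nonane 9 (not isolated)
Conditions: 9-BBN, THF, 0 °C to rt; then NaOH, H2O2, 0 °C to rt
Reagents that add atoms: 9-borabicyclo[3.3.1]nonane, B1C2CCCC1CCC2 (in 9 only); hydrogen peroxide, OO
Why: Hydroboration–oxidation in which the bulky 9-BBN places boron on the terminal carbon (anti-Markovnikov) and alkaline peroxide replaces boron by hydroxyl, giving the primary alcohol while the ethers and both stereocentres stay untouched.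

Step 5
Reactants: 10 (3S,4R)-4-[3-(benzyloxy)-4,5-dimethoxyphenyl]-3-methyl-4-[(3,4,5-trimethoxyphenyl)methoxy]butan-1-ol
Product: 11 (3S,4R)-4-[3-(benzyloxy)-4,5-dimethoxyphenyl]-3-methyl-4-[(3,4,5-trimethoxyphenyl)methoxy]butanoic acid
Conditions: TEMPO (cat.), PhI(OAc)2, MeCN/H2O, rt
Reagents that add atoms: water, O
Why: Nitroxyl (oxoammonium) catalysed oxidation with PhI(OAc)2 as terminal oxidant takes the primary alcohol through the aldehyde hydrate to the carboxylic acid under near-neutral conditions that benzyl ethers and electron-rich arenes tolerate.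

Step 6
Reactants: 11 (3S,4R)-4-[3-(benzyloxy)-4,5-dimethoxyphenyl]-3-methyl-4-[(3,4,5-trimethoxyphenyl)methoxy]butanoic acid
Product: 12 methyl (3S,4R)-4-[3-(benzyloxy)-4,5-dimethoxyphenyl]-3-methyl-4-[(3,4,5-trimethoxyphenyl)methoxy]butanoate
Conditions: MeI, K2CO3, DMF, rt
Reagents that add atoms: iodomethane, CI
Why: SN2 O-methylation of the potassium carboxylate gives the methyl ester needed for enolate chemistry, and no stereocentre is alpha to the carboxyl group.

Step 7
Reactants: 12 methyl (3S,4R)-4-[3-(benzyloxy)-4,5-dimethoxyphenyl]-3-methyl-4-[(3,4,5-trimethoxyphenyl)methoxy]butanoate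
Product: 14 methyl (3S,4R)-4-[3-(benzyloxy)-4,5-dimethoxyphenyl]-2-diazo-3-methyl-4-[(3,4,5-trimethoxyphenyl)methoxy]butanoate, via alpha-trifluoroacetyl ester 13 (not isolated)
Conditions: LiN(SiMe3)2, THF, −78 °C; CF3CO2CH2CF3; aq. HCl quench; crude 13, 4-AcNHC6H4SO2N3, Et3N, H2O, MeCN, rt
Reagents that add atoms: 2,2,2-trifluoroethyl trifluoroacetate, O=C(OCC(F)(F)F)C(F)(F)F (in 13 only); 4-acetamidobenzenesulfonyl azide, CC(=O)Nc1ccc(cc1)S(=O)(=O)N=[N+]=[N-]
Why: Deacylative Regitz diazo transfer in which Claisen-type C-trifluoroacetylation of the lithium enolate gives the activated 1,3-dicarbonyl 13, which adds the sulfonyl azide and fragments with passage of the trifluoroacetyl group to the sulfonamide nitrogen, leaving the diazo group on C4, while C3 is not enolisable and the C2 alkoxy group, gamma to the ester, cannot be eliminated.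

Step 8
Reactants: 14 methyl (3S,4R)-4-[3-(benzyloxy)-4,5-dimethoxyphenyl]-2-diazo-3-methyl-4-[(3,4,5-trimethoxyphenyl)methoxy]butanoate
Product: 15 methyl (2S,3S,4S,5R)-5-[3-(benzyloxy)-4,5-dimethoxyphenyl]-4-methyl-2-(3,4,5-trimethoxyphenyl)oxolane-3-carboxylate
Conditions: Rh2(O2CCPh3)4 (1 mol%), CH2Cl2, −78 °C to rt, slow addition of 14
Reagents that add atoms: none
Why: Rh2(O2CCPh3)4 expels N2 from 14 to give an electrophilic rhodium carbenoid at C4, which inserts through a concerted, hydride-transfer-like three-centre transition state into a C5–H bond of the O–CH2–aryl group, the most hydridic C–H within reach because it is benzylic to the electron-rich ring B and alpha to O1; this is the established dirhodium-catalysed 1,5 C–H insertion of alpha-diazo esters next to an ether oxygen that gives tetrahydrofuran-3-carboxylates. The tetrahydrofuran closes in the 1,5 mode by formation of the C4–C5 bond, with C2 and C3 carried over unchanged from 14. C5 is set by which diastereotopic benzylic hydrogen reacts: the envelope-like transition state that keeps ring B pseudo-equatorial, on the side of ring A and away from the carboxylate wall of the catalyst, should give the 2,5-cis-diaryl ring with retention at C5. C4 is set in the same event with the ester anti to both the C3 methyl and ring B, and since this is also the thermodynamic arrangement a C4 epimer would be converged on 15 by brief treatment with DBU. The step needs chemoselectivity over 1,2-hydride migration from C3 and over attack of the carbenoid on the ortho carbons of ring A; the C3–H bond is inductively deactivated by the C2 oxygen, bulky triphenylacetate ligands and low temperature disfavour the migration, and the doubly activated C5–H should outcompete aromatic substitution.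

Step 9
Reactants: 15 methyl (2S,3S,4S,5R)-5-[3-(benzyloxy)-4,5-dimethoxyphenyl]-4-methyl-2-(3,4,5-trimethoxyphenyl)oxolane-3-carboxylate
Product: 16 [(2S,3R,4S,5R)-5-[3-(benzyloxy)-4,5-dimethoxyphenyl]-4-methyl-2-(3,4,5-trimethoxyphenyl)oxolan-3-yl]methanol
Conditions: LiAlH4, THF, 0 °C
Reagents that add atoms: none
Why: Hydride reduction of the ester to the primary alcohol, which at 0 °C is faster than enolisation at C4 and leaves the benzyl and aryl ethers untouched.

Step 10
Reactants: 16 [(2S,3R,4S,5R)-5-[3-(benzyloxy)-4,5-dimethoxyphenyl]-4-methyl-2-(3,4,5-trimethoxyphenyl)oxolan-3-yl]methanol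
Product: 17 [(2S,3R,4S,5R)-5-[3-(benzyloxy)-4,5-dimethoxyphenyl]-4-methyl-2-(3,4,5-trimethoxyphenyl)oxolan-3-yl]methyl methanesulfonate
Conditions: MsCl, Et3N, CH2Cl2, 0 °C
Reagents that add atoms: methanesulfonyl chloride, CS(=O)(=O)Cl
Why: Sulfonylation of the primary alcohol turns the hydroxyl into a leaving group without involving any stereocentre.

Step 11
Reactants: 17 [(2S,3R,4S,5R)-5-[3-(benzyloxy)-4,5-dimethoxyphenyl]-4-methyl-2-(3,4,5-trimethoxyphenyl)oxolan-3-yl]methyl methanesulfonate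
Product: 18 (2R,3S,4S,5S)-2-[3-(benzyloxy)-4,5-dimethoxyphenyl]-3,4-dimethyl-5-(3,4,5-trimethoxyphenyl)oxolane
Conditions: LiBHEt3, THF, 0 °C to rt
Reagents that add atoms: none
Why: SN2 displacement of the primary mesylate by the strong hydride donor LiBHEt3 gives the C4 methyl group, and the ring stereocentres are untouched because substitution occurs at the exocyclic CH2.

Step 12
Reactants: 18 (2R,3S,4S,5S)-2-[3-(benzyloxy)-4,5-dimethoxyphenyl]-3,4-dimethyl-5-(3,4,5-trimethoxyphenyl)oxolane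
Product: 19 5-[(2R,3S,4S,5S)-3,4-dimethyl-5-(3,4,5-trimethoxyphenyl)oxolan-2-yl]-2,3-dimethoxyphenol
Conditions: H2 (1 atm), 10% Pd/C, EtOAc, rt
Reagents that add atoms: none
Why: Catalytic hydrogenolysis cleaves the aryl benzyl ether much faster than the hindered benzylic C–O bonds of the tetrahydrofuran in a neutral aprotic solvent, releasing the phenol of ring A without affecting any stereocentre.

**Compound list**

1 | 3-hydroxy-4,5-dimethoxybenzaldehyde | COc1cc(C=O)cc(O)c1OC | starting material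
2 | 3-(benzyloxy)-4,5-dimethoxybenzaldehyde | COc1cc(C=O)cc(OCc2ccccc2)c1OC | intermediate
3 | cis-2-butene, (Z)-but-2-ene | C/C=C\C | starting material
4 | B-[(Z)-but-2-en-1-yl]bis[(1S,2R,3S,5S)-2,6,6-trimethylbicyclo[3.1.1]heptan-3-yl]borane | C/C=C\CB([C@H]1C[C@H]2C[C@@H]([C@@H]1C)C2(C)C)[C@H]1C[C@H]2C[C@@H]([C@@H]1C)C2(C)C | intermediate (not isolated)
5 | (1R,2S)-1-[3-(benzyloxy)-4,5-dimethoxyphenyl]-2-methylbut-3-en-1-yl bis[(1S,2R,3S,5S)-2,6,6-trimethylbicyclo[3.1.1]heptan-3-yl]borinate | COc1cc([C@H](OB([C@H]2C[C@H]3C[C@@H]([C@@H]2C)C3(C)C)[C@H]2C[C@H]3C[C@@H]([C@@H]2C)C3(C)C)[C@@H](C)C=C)cc(OCc2ccccc2)c1OC | intermediate (not isolated)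
6 | (1R,2S)-1-[3-(benzyloxy)-4,5-dimethoxyphenyl]-2-methylbut-3-en-1-ol | COc1cc([C@H](O)[C@@H](C)C=C)cc(OCc2ccccc2)c1OC | intermediate
7 | 3,4,5-trimethoxybenzyl chloride | COc1cc(CCl)cc(OC)c1OC | starting material
8 | 1-(benzyloxy)-2,3-dimethoxy-5-[(1R,2S)-2-methyl-1-[(3,4,5-trimethoxyphenyl)methoxy]but-3-en-1-yl]benzene | COc1cc([C@H](OCc2cc(OC)c(OC)c(OC)c2)[C@@H](C)C=C)cc(OCc2ccccc2)c1OC | intermediate
9 | 9-[(3S,4R)-4-[3-(benzyloxy)-4,5-dimethoxyphenyl]-3-methyl-4-[(3,4,5-trimethoxyphenyl)methoxy]butyl]-9-borabicyclo[3.3.1]nonane | COc1cc([C@H](OCc2cc(OC)c(OC)c(OC)c2)[C@@H](C)CCB2C3CCCC2CCC3)cc(OCc2ccccc2)c1OC | intermediate (not isolated)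
10 | (3S,4R)-4-[3-(benzyloxy)-4,5-dimethoxyphenyl]-3-methyl-4-[(3,4,5-trimethoxyphenyl)methoxy]butan-1-ol | COc1cc([C@H](OCc2cc(OC)c(OC)c(OC)c2)[C@@H](C)CCO)cc(OCc2ccccc2)c1OC | intermediate
11 | (3S,4R)-4-[3-(benzyloxy)-4,5-dimethoxyphenyl]-3-methyl-4-[(3,4,5-trimethoxyphenyl)methoxy]butanoic acid | COc1cc([C@H](OCc2cc(OC)c(OC)c(OC)c2)[C@@H](C)CC(O)=O)cc(OCc2ccccc2)c1OC | intermediate
12 | methyl (3S,4R)-4-[3-(benzyloxy)-4,5-dimethoxyphenyl]-3-methyl-4-[(3,4,5-trimethoxyphenyl)methoxy]butanoate | COc1cc([C@H](OCc2cc(OC)c(OC)c(OC)c2)[C@@H](C)CC(=O)OC)cc(OCc2ccccc2)c1OC | intermediate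
13 | methyl (3S,4R)-4-[3-(benzyloxy)-4,5-dimethoxyphenyl]-3-methyl-2-(trifluoroacetyl)-4-[(3,4,5-trimethoxyphenyl)methoxy]butanoate (C2 epimers and enol) | COc1cc([C@H](OCc2cc(OC)c(OC)c(OC)c2)[C@@H](C)C(C(=O)C(F)(F)F)C(=O)OC)cc(OCc2ccccc2)c1OC | intermediate (not isolated)
14 | methyl (3S,4R)-4-[3-(benzyloxy)-4,5-dimethoxyphenyl]-2-diazo-3-methyl-4-[(3,4,5-trimethoxyphenyl)methoxy]butanoate | COc1cc([C@H](OCc2cc(OC)c(OC)c(OC)c2)[C@@H](C)C(=[N+]=[N-])C(=O)OC)cc(OCc2ccccc2)c1OC | intermediate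
15 | methyl (2S,3S,4S,5R)-5-[3-(benzyloxy)-4,5-dimethoxyphenyl]-4-methyl-2-(3,4,5-trimethoxyphenyl)oxolane-3-carboxylate | COc1cc([C@@H]2O[C@H](c3cc(OC)c(OC)c(OC)c3)[C@@H](C(=O)OC)[C@@H]2C)cc(OCc3ccccc3)c1OC | intermediate
16 | [(2S,3R,4S,5R)-5-[3-(benzyloxy)-4,5-dimethoxyphenyl]-4-methyl-2-(3,4,5-trimethoxyphenyl)oxolan-3-yl]methanol | COc1cc([C@@H]2O[C@H](c3cc(OC)c(OC)c(OC)c3)[C@@H](CO)[C@@H]2C)cc(OCc3ccccc3)c1OC | intermediate
17 | [(2S,3R,4S,5R)-5-[3-(benzyloxy)-4,5-dimethoxyphenyl]-4-methyl-2-(3,4,5-trimethoxyphenyl)oxolan-3-yl]methyl methanesulfonate | COc1cc([C@@H]2O[C@H](c3cc(OC)c(OC)c(OC)c3)[C@@H](COS(C)(=O)=O)[C@@H]2C)cc(OCc3ccccc3)c1OC | intermediate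
18 | (2R,3S,4S,5S)-2-[3-(benzyloxy)-4,5-dimethoxyphenyl]-3,4-dimethyl-5-(3,4,5-trimethoxyphenyl)oxolane | COc1cc([C@@H]2O[C@H](c3cc(OC)c(OC)c(OC)c3)[C@@H](C)[C@@H]2C)cc(OCc3ccccc3)c1OC | intermediate
19 | 5-[(2R,3S,4S,5S)-3,4-dimethyl-5-(3,4,5-trimethoxyphenyl)oxolan-2-yl]-2,3-dimethoxyphenol | COc1cc([C@@H]2O[C@H](c3cc(OC)c(OC)c(OC)c3)[C@@H](C)[C@@H]2C)cc(O)c1OC | target

Total step count: 12
Longest linear sequence: 12 steps (1 to 19)

**Steps most likely to fail**

Step 8. The carbenoid may be consumed by 1,2-hydride migration from C3 or by electrophilic attack on ring A before it reaches the C5–H bond, or it may take the wrong diastereotopic benzylic hydrogen. The fallback sets out from 6 and comes back at 18, building the ring by lactone arylation and reduction instead of C–H insertion. Hydroboration of 6 (9-BBN, then NaOH/H2O2) would give (1R,2S)-1-[3-(benzyloxy)-4,5-dimethoxyphenyl]-2-methylbutane-1,4-diol F1. TEMPO/PhI(OAc)2 oxidation of its primary alcohol with lactol capture would give the cis lactone (4S,5R)-5-[3-(benzyloxy)-4,5-dimethoxyphenyl]-4-methyloxolan-2-one F2. Enolate methylation (LiN(SiMe3)2, MeI, THF, −78 °C) on the face opposite the C4 methyl and the aryl group would give (3S,4S,5R)-5-[3-(benzyloxy)-4,5-dimethoxyphenyl]-3,4-dimethyloxolan-2-one F3. 3,4,5-Trimethoxyphenyllithium F4, made from commercial 5-bromo-1,2,3-trimethoxybenzene and n-BuLi at −78 °C, would add once to F3 to give the hemiketal (3S,4S,5R)-5-[3-(benzyloxy)-4,5-dimethoxyphenyl]-3,4-dimethyl-2-(3,4,5-trimethoxyphenyl)oxolan-2-ol F5. Et3SiH/BF3·OEt2 in CH2Cl2 at −78 °C would reduce the derived oxocarbenium ion, with hydride entering the envelope so that ring B ends trans to the neighbouring methyl, which gives 18.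

Step 7. C-trifluoroacetylation of the ester enolate may be incomplete or lose out to Claisen self-condensation, so that diazo transfer stalls. The fallback sets out from 12 and comes back at 14, introducing nitrogen as an azide instead of by acyl-activated diazo transfer. The potassium enolate of 12 (KN(SiMe3)2, THF, −78 °C) would be azidated with 2,4,6-triisopropylbenzenesulfonyl azide and quenched with acetic acid to give methyl (3S,4R)-2-azido-4-[3-(benzyloxy)-4,5-dimethoxyphenyl]-3-methyl-4-[(3,4,5-trimethoxyphenyl)methoxy]butanoate F6 as a mixture of C2 epimers. N-Succinimidyl 3-(diphenylphosphino)propanoate in aqueous THF, followed by NaHCO3, would then convert the azide into the diazo group (phosphine-mediated azide-to-diazo conversion), giving 14.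

Step 2. Facial selectivity may be incomplete, or the crotyl reagent may isomerise from Z to E before it adds, giving enantiomeric or anti alcohol that erodes the purity of every later compound. The fallback sets out from 2 and comes back at 12, using auxiliary control instead of reagent control.
- Syn aldol addition (Evans type) of the dibutylboron enolate of (4R)-4-benzyl-3-propanoyl-1,3-oxazolidin-2-one (Bu2BOTf, i-Pr2NEt, CH2Cl2, −78 to 0 °C) to 2 would give (4R)-4-benzyl-3-[(2R,3R)-3-[3-(benzyloxy)-4,5-dimethoxyphenyl]-3-hydroxy-2-methylpropanoyl]-1,3-oxazolidin-2-one F7, purifiable by crystallisation.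
- Its hydroxyl would be alkylated under acid catalysis (TfOH cat., CH2Cl2, 0 °C) with 3,4,5-trimethoxybenzyl 2,2,2-trichloroacetimidate F8 (from 3,4,5-trimethoxybenzyl alcohol, CCl3CN, DBU) to give (4R)-4-benzyl-3-[(2R,3R)-3-[3-(benzyloxy)-4,5-dimethoxyphenyl]-2-methyl-3-[(3,4,5-trimethoxyphenyl)methoxy]propanoyl]-1,3-oxazolidin-2-one F9.
- LiOH/H2O2 in THF/H2O would release (2R,3R)-3-[3-(benzyloxy)-4,5-dimethoxyphenyl]-2-methyl-3-[(3,4,5-trimethoxyphenyl)methoxy]propanoic acid F10.
- Arndt–Eistert homologation would follow: i-BuOCOCl and N-methylmorpholine, then CH2N2, to (3R,4R)-4-[3-(benzyloxy)-4,5-dimethoxyphenyl]-1-diazo-3-methyl-4-[(3,4,5-trimethoxyphenyl)methoxy]butan-2-one F11, then Wolff rearrangement with PhCO2Ag, Et3N, MeOH, with retention at the migrating carbon, to give 12.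

**Further compounds**

F1 | step 8 | (1R,2S)-1-[3-(benzyloxy)-4,5-dimethoxyphenyl]-2-methylbutane-1,4-diol | COc1cc([C@H](O)[C@@H](C)CCO)cc(OCc2ccccc2)c1OC
F2 | step 8 | (4S,5R)-5-[3-(benzyloxy)-4,5-dimethoxyphenyl]-4-methyloxolan-2-one | COc1cc([C@@H]2OC(=O)C[C@@H]2C)cc(OCc3ccccc3)c1OC
F3 | step 8 | (3S,4S,5R)-5-[3-(benzyloxy)-4,5-dimethoxyphenyl]-3,4-dimethyloxolan-2-one | COc1cc([C@@H]2OC(=O)[C@@H](C)[C@@H]2C)cc(OCc3ccccc3)c1OC
F4 | step 8 | 3,4,5-trimethoxyphenyllithium | [Li]c1cc(OC)c(OC)c(OC)c1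
F5 | step 8 | (3S,4S,5R)-5-[3-(benzyloxy)-4,5-dimethoxyphenyl]-3,4-dimethyl-2-(3,4,5-trimethoxyphenyl)oxolan-2-ol (anomer mixture) | COc1cc([C@@H]2OC(O)(c3cc(OC)c(OC)c(OC)c3)[C@@H](C)[C@@H]2C)cc(OCc3ccccc3)c1OC
F6 | step 7 | methyl (3S,4R)-2-azido-4-[3-(benzyloxy)-4,5-dimethoxyphenyl]-3-methyl-4-[(3,4,5-trimethoxyphenyl)methoxy]butanoate (C2 epimers) | COc1cc([C@H](OCc2cc(OC)c(OC)c(OC)c2)[C@@H](C)C(N=[N+]=[N-])C(=O)OC)cc(OCc2ccccc2)c1OC
F7 | step 2 | (4R)-4-benzyl-3-[(2R,3R)-3-[3-(benzyloxy)-4,5-dimethoxyphenyl]-3-hydroxy-2-methylpropanoyl]-1,3-oxazolidin-2-one | COc1cc([C@H](O)[C@@H](C)C(=O)N2[C@H](Cc3ccccc3)COC2=O)cc(OCc2ccccc2)c1OC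
F8 | step 2 | 3,4,5-trimethoxybenzyl 2,2,2-trichloroacetimidate | COc1cc(COC(=N)C(Cl)(Cl)Cl)cc(OC)c1OC
F9 | step 2 | (4R)-4-benzyl-3-[(2R,3R)-3-[3-(benzyloxy)-4,5-dimethoxyphenyl]-2-methyl-3-[(3,4,5-trimethoxyphenyl)methoxy]propanoyl]-1,3-oxazolidin-2-one | COc1cc([C@H](OCc2cc(OC)c(OC)c(OC)c2)[C@@H](C)C(=O)N2[C@H](Cc3ccccc3)COC2=O)cc(OCc2ccccc2)c1OC
F10 | step 2 | (2R,3R)-3-[3-(benzyloxy)-4,5-dimethoxyphenyl]-2-methyl-3-[(3,4,5-trimethoxyphenyl)methoxy]propanoic acid | COc1cc([C@H](OCc2cc(OC)c(OC)c(OC)c2)[C@@H](C)C(O)=O)cc(OCc2ccccc2)c1OC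
F11 | step 2 | (3R,4R)-4-[3-(benzyloxy)-4,5-dimethoxyphenyl]-1-diazo-3-methyl-4-[(3,4,5-trimethoxyphenyl)methoxy]butan-2-one | COc1cc([C@H](OCc2cc(OC)c(OC)c(OC)c2)[C@@H](C)C(=O)C=[N+]=[N-])cc(OCc2ccccc2)c1OC
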